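**The question.** One question stood: the apparent order in E in the flask at 50% conversion of G.

| flask | G | E | remark |
|---|---|---|---|
| north | 0.18 M | 130 µM | run made earlier |
| south-east | 0.18 M | 200 µM | run made earlier |
| flask | 0.18 M | 90 µM |  |

- north (time / min: Q / %): 2.50: 38; 4.00: 61; 6.00: 93; 8.00: 97; 12.0: 98; 20.0: 101; 30.0: 97
- south-east (time / min: Q / %): 2.50: 63; 4.00: 95; 6.00: 98; 8.00: 101; 12.0: 99; 20.0: 99; 30.0: 99

(readings scatter by 1.5 percentage points)

- what has gone from G into another species counts as reacted, even if it can come back

1. apparent order in E when 50% of the G are converted (percent change of the rate of making Q for one percent more E charged)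

**Crossing times.** I first read when each run crossed 50%. North passed it between 2.50 min and 4.00 min, and straight interpolation put the crossing at 3.28 min. South-east, read along a straight line from zero to its first point, crossed at 1.98 min.

**Enzyme dose.** North gave 427 µM·min of what I called the enzyme dose, the [E] charged times the crossing time. Held frozen, that dose put the flask's crossing at 4.74 min and made the order exactly one.

**Weak link.** South-east's dose was 397 µM·min, so north's was larger than south-east's by a factor of 1.08, a reading that carries the scatter of 1.5 percentage points. The slower run had needed more dose, as if E wore out, so I unfroze the dose. As a working assumption, which these few readings do not test, I took the rate at that conversion to go as one over the crossing time. The two crossing times then gave an order of 1.17, and I committed to that.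

**The forecast.** The forecast stood lower than my figure, at 1.05, with the words “The slight excess might reflect a small poison or activation effect”.

**The result.** The flask gave 1.2. At 5.00 min the flask's E stood at 81.1% of its charge, with X at 18.9%.

    G + E → Q + E, rate k1*[G]*[E]/(1 + ([G]/Km1) + ([G]/Ksi1)^2) (0.410 M, 0.0510 M, k = 230 M⁻¹ s⁻¹)
    G ⇌ J (K = 15.0, k = 1.00 × 10⁻⁴ s⁻¹)
    E → X (k = 7.00 × 10⁻⁴ s⁻¹)

The north dose over the flask's 90 µM gives a crossing at 4.74 min, and the flask took 4.74 min. That time multiplied by the constant of the step from E to X, 0.042 min⁻¹, gives 0.199, and the flask's order stands 0.200 above one.

The earlier runs and the new flask are simulated for an exercise, and the scatter is random.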